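Remark on the chemistry: the target has a centre of inversion and is achiral (meso), so its four stereodescriptors are treated as a relative configuration. Twofold reactions of the symmetric intermediates are written as single steps, and the singly reacted species on the way are not listed separately.

## Analysis of the target

Compound 17 is a tetrasubstituted cyclobutane. Taking the ring carbons in the order of the SMILES string, Ca and Cc each carry a 3,4-dimethoxyphenyl ring, and Cb and Cd each carry a carbonyl group that forms an imide with the nitrogen of a 5,6-dihydropyridin-2(1H)-one ring. The substitution is head-to-tail and the relative configuration is trans (Ca/Cb), cis (Cb/Cc), trans (Cc/Cd), cis (Cd/Ca). The two aryl groups therefore lie on opposite faces, as do the two acyl groups, and only relative configuration has to be controlled. The sensitive parts are the two N-acyl enelactams (acyl donors and Michael acceptors), the centres Cb and Cd (α to a carbonyl, so able to epimerise), and the strained ring with its two electron-rich benzylic positions. The difficulty is to place two kinds of substituent on a four-membered ring with both the 1,3-alternation and this cis/trans pattern, which a [2+2] dimerisation in solution would not control. The strategy rests on one feature: the arene carbon bonded to Ca, and likewise the one bonded to Cc, can be a former carboxyl carbon. All four ring substituents are then carboxyl-derived, and the ring with its configuration is that of the commercial dianhydride 1, whose two anhydride bridges span exactly the cis pairs Cb/Cc and Cd/Ca.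

## Retrosynthetic reasoning

The two imide C–N bonds are cut first, leading to diacid 14 (the α-truxillic-type 2,4-bis(3,4-dimethoxyphenyl)cyclobutane-1,3-dicarboxylic acid) and two molecules of lactam 15. The imide is the most fragile function of 17, so it is made last; the forward reaction must acylate the lactam nitrogen through the mixed anhydride 16 without enolising Cb or Cd.

The carboxyl groups of 14 are taken back to the primary alcohols of diol 12, which is carried as its bis-silyl ether 11. No C–C bond is cut here. The gain is that Cb and Cd bear no carbonyl group while the arenes are built, so nothing on the ring can epimerise until the penultimate step. The forward oxidation passes through dialdehyde 13 and must be mild at that stage.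

Each benzene ring of 11 is taken back to a 4,5-dimethoxycyclohexa-1,4-diene ring in 10. This is a change of oxidation level only; the forward step is a dehydrogenation, which is easy because the product is an arene.

The key disconnection cuts each six-membered ring of 10 at two bonds, C1–C6 and C2–C3 (C1 being the ring carbon on Ca or Cc). This gives the diyne 8 and two molecules of the symmetric diene 9. The cut is made here and not at the Ca–aryl bond because it needs no reactive centre on a ring stereocentre: the alkyne carbon that becomes C1 is already attached to Ca or Cc. The forward reaction has to join an unactivated terminal alkyne and an electron-rich diene twice on one substrate, which calls for cobalt catalysis rather than heat.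

The terminal alkynes of 8, reached from diol 7 by silylation, are cut at the triple bond. Each arises by one-carbon homologation of an aldehyde in 6, the open-chain tautomer of bis-lactol 4. The lactol form masks the aldehydes and holds each one cis to its neighbouring CH2O group.

Bis-lactol 4 comes from the head-to-tail bis-lactone 3 by partial reduction. Lactone 3 comes from dianhydride 1 by reducing one carbonyl of each anhydride ring, through the hydroxy acid 2. In 3 the carbonyl carbons on Ca and Cc are kept for the arenes, and the carbons on Cb and Cd are parked as CH2O groups until they are reoxidised. The reduction cannot distinguish the two carbonyls of an anhydride ring, so 3 must be separated from its regioisomer. That is the one price paid for buying the ring with all four stereocentres in place.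

## Alternatives that were turned down

Alternative 1: The imide C–N bonds are formed first. The lithium amide of lactam 15 would open both anhydride rings of 1 at the carbonyls on Cb and Cd to give the diacid bis-imide A1, whose remaining carboxyl groups on Ca and Cc would then be exchanged for aryl groups by decarboxylative arylation.
- For it: it is the shortest plan by a wide margin, the anhydride is its own activating group, and both building blocks are used directly. On step count it is clearly stronger than the chosen route.
- Against it: the opening is as blind to head-to-tail versus head-to-head as the reduction of 1 is. In A1 each carboxylate sits cis and vicinal to an activated N-acyl lactam, so it can close back to the anhydride and expel 15. The arylation would pass through radicals at Ca and Cc, each flanked by one substituent on either face, so no facial bias is expected; and it would have to run in the presence of two radical- and nucleophile-accepting enelactams.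
- Comparison: the chosen route gives up brevity for a sequence in which the fragile imides appear only at the end and no reactive intermediate is ever generated on a ring carbon.

Alternative 2: The cyclobutane is made by ring contraction of a pyrrolidine. The metalated azomethine ylide of the glycine imine A2 would add to the (Z)-acrylate A3 under a copper catalyst with a bulky bisphosphine, forming the Ca–Cb and Cc–Cd bonds and giving pyrrolidine A4 (2,5-cis, 3,4-cis, 2,3-trans). Extrusion of nitrogen would then form the fourth ring bond.
- For it: it is convergent, sets all four centres in one catalytic cycloaddition from simple aromatic precursors, and either enantiomer of A4 leads to the same meso cyclobutane. On convergence it is stronger than the chosen linear route.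
- Against it: the cycloaddition must be exo-selective with a β-aryl (Z)-acrylate, a sluggish dipolarophile that isomerises easily. The nitrogen extrusion proceeds through a 1,4-biradical that here is benzylic at one end and α to an ester at the other. Such a long-lived biradical can rotate before closure or fragment into two alkenes, so the configuration won in the cycloaddition is at risk in the very step that forms the ring. The esters would then have to be hydrolysed next to epimerisable centres.
- Comparison: the chosen route never forms the four-membered ring and never has to defend it against cleavage. It pays with more steps.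

Alternative 3: The two Ca–aryl and Cc–aryl bonds are made by directed C–H arylation. The trans bis(quinolin-8-yl)amide A5 and aryl iodide A6 would react under divalent palladium catalysis with a silver carboxylate to give the diaryl bis-amide A7, which after cleavage of the auxiliaries would give 14.
- For it: the aryl groups are bought rather than built, arylation of cyclobutane C–H bonds cis to such an amide is well established, and the sequence is shorter. In precedent for the C–C bond formation and in step count it is stronger than the chosen route.
- Against it: each methylene carbon of A5 is flanked by both amides. The target requires each amide to direct exactly one arylation, at different carbons, so that the aryl groups end on opposite faces. One amide arylating both of its neighbours would give the cis-diaryl diastereomer, and further arylation is possible. Two hindered auxiliary amides must then be cleaved under forcing conditions at centres that can epimerise.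
- Comparison: the chosen route has no diastereoselective event at all and no auxiliary to remove. It offers certainty of configuration in place of brevity.

Key step: step 5

## Route

Step 1
Reactants: 1 (1α,2α,3β,4β)-cyclobutane-1,2,3,4-tetracarboxylic 1,2:3,4-dianhydride
Product: 3 head-to-tail bis-lactone 4,9-dioxatricyclo[5.3.0.0(2,6)]decane-3,8-dione (cis-anti-cis), via 2,4-bis(hydroxymethyl)cyclobutane-1,3-dicarboxylic acid 2 (not isolated)
Conditions: NaBH4 (2.2 equiv), THF–DMF, 0 °C to rt; then 6 M HCl, rt; crystallisation or chromatography to remove the head-to-head regioisomer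
Reagents that add atoms: none
Why: Hydride adds to one carbonyl of each anhydride ring, the ring-opened aldehyde carboxylate is reduced on to the hydroxy carboxylate 2, and acid closes the cis-fused γ-lactones (borohydride reduction of a cyclic anhydride to a lactone) without touching the ring stereocentres. No regiocontrol is expected, so at best about half of the material can be 3; it is centrosymmetric and free of a net dipole, unlike its polar head-to-head isomer, which should make the separation practicable.

Step 2
Reactants: 3 head-to-tail bis-lactone
Product: 4 bis-lactol 4,9-dioxatricyclo[5.3.0.0(2,6)]decane-3,8-diol (mixture of anomers)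
Conditions: i-Bu2AlH (2.4 equiv), CH2Cl2–THF, −78 °C; MeOH, then Na2SO4·10H2O, filtration
Reagents that add atoms: none
Why: At −78 °C each γ-lactone takes up one hydride and the tetrahedral aluminium alkoxide persists until work-up (partial reduction of a lactone to a lactol); the cis ring fusions are retained and the non-aqueous work-up avoids loss of the polar product.

Step 3
Reactants: 4 bis-lactol; 5 dimethyl (1-diazo-2-oxopropyl)phosphonate
Product: 7 [(1α,2α,3β,4β)-2,4-diethynylcyclobutane-1,3-diyl]dimethanol, via 2,4-bis(hydroxymethyl)cyclobutane-1,3-dicarbaldehyde 6 (not isolated)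
Conditions: 5 (3 equiv), K2CO3 (4 equiv), MeOH, 0 °C to rt
Reagents that add atoms: dimethyl (1-diazo-2-oxopropyl)phosphonate (5), COP(=O)(OC)C(=[N+]=[N-])C(C)=O
Why: The lactol equilibrates with hydroxy aldehyde 6; methanolysis of 5 gives the dimethyl (diazomethyl)phosphonate anion, which olefinates the aldehyde, loses N2 and rearranges by a 1,2-hydrogen shift to the terminal alkyne (Ohira–Bestmann form of the Seyferth–Gilbert homologation). The former lactone carbonyl carbon becomes the alkyne carbon on Ca and Cc, and the mild carbonate base together with the lactol masking should keep these α-centres from epimerising.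

Step 4
Reactants: 7 diyne diol
Product: 8 bis(tert-butyldimethylsilyl) ether of [(1α,2α,3β,4β)-2,4-diethynylcyclobutane-1,3-diyl]dimethanol
Conditions: t-BuMe2SiCl (2.5 equiv), imidazole (5 equiv), DMF, rt
Reagents that add atoms: tert-butyl(chloro)dimethylsilane, CC(C)(C)[Si](C)(C)Cl
Why: Imidazole-promoted silylation of two unhindered primary alcohols; it removes the free hydroxyl groups before the Lewis acidic cobalt/zinc step and gives a non-polar, easily handled diyne.

Step 5
Reactants: 8 bis-silylated diyne; 9 2,3-dimethoxybuta-1,3-diene
Product: 10 bis(tert-butyldimethylsilyl) ether of [(1α,2α,3β,4β)-2,4-bis(4,5-dimethoxycyclohexa-1,4-dien-1-yl)cyclobutane-1,3-diyl]dimethanol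
Conditions: 9 (4 equiv), CoBr2(dppe) (10 mol %; dppe = 1,2-bis(diphenylphosphino)ethane), Zn powder (20 mol %), ZnI2 (20 mol %), CH2Cl2, rt; filtration through basic alumina, crude carried on
Reagents that add atoms: 2,3-dimethoxybuta-1,3-diene (9), C=C(OC)C(OC)=C
Why: Zn reduces CoBr2(dppe) to monovalent cobalt and ZnI2 removes halide, so that a cationic cobalt–dppe fragment binds the s-cis diene and one terminal alkyne; oxidative cyclisation joins an alkyne carbon to a diene terminus and gives a cobaltacycle of trivalent cobalt, and reductive elimination forms the second C–C bond, releases the cyclohexa-1,4-diene and returns monovalent cobalt. The closest known reaction type is the cobalt-catalysed neutral [4+2] cycloaddition of unactivated terminal alkynes with 2,3-disubstituted buta-1,3-dienes, which tolerates silyl ethers; the 2,3-dialkoxy diene and the twofold use on one substrate are extensions of it. Each of the two six-membered rings closes in this intermolecular metal-mediated [4+2] mode, two C–C bonds per ring, and the alkyne carbon on Ca or Cc becomes C1 of a 4,5-dimethoxycyclohexa-1,4-dien-1-yl group. No stereocentre is created, since every new ring carbon is sp2 or CH2, and Ca to Cd are spectators that at no point carry a radical, a carbanion or a carbonyl group. The diene is symmetric, so both orientations give the same adduct and there is no regiochemical question. The selectivity needed is chemoselectivity for the cross [4+2] over alkyne cyclotrimerisation and diene oligomerisation; it is secured by the excess of diene, by the bisphosphine ligand and by the trans-1,3 placement of the two ethynyl groups on opposite faces of the ring, which keeps them from binding one cobalt centre together. The silyl ethers prevent ZnI2-promoted addition of an alcohol to the enol ether diene and alkoxide binding to cobalt.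

Step 6
Reactants: 10 bis(cyclohexadienyl) cycloadduct
Product: 11 bis(tert-butyldimethylsilyl) ether of [(1α,2α,3β,4β)-2,4-bis(3,4-dimethoxyphenyl)cyclobutane-1,3-diyl]dimethanol
Conditions: DDQ (2.2 equiv), toluene, 0 °C to rt
Reagents that add atoms: none
Why: DDQ abstracts hydride from a doubly allylic CH2 of each 1,4-diene to give a methoxy-stabilised cyclohexadienyl cation that loses a proton (quinone dehydrogenation of a cyclohexa-1,4-diene to the arene); with C1 on the cyclobutane and the methoxy groups on C4 and C5, each ring becomes a 3,4-dimethoxyphenyl group. Stoichiometric oxidant at or below room temperature should leave the benzylic cyclobutane C–H bonds alone.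

Step 7
Reactants: 11 bis-silyl ether
Product: 12 [(1α,2α,3β,4β)-2,4-bis(3,4-dimethoxyphenyl)cyclobutane-1,3-diyl]dimethanol
Conditions: Bu4NF (2.5 equiv), THF, rt
Reagents that add atoms: none
Why: Fluoride cleaves the two Si–O bonds (desilylation); nothing else in 11 is sensitive to fluoride or to the mildly basic medium.

Step 8
Reactants: 12 diaryl diol
Product: 14 (1α,2α,3β,4β)-2,4-bis(3,4-dimethoxyphenyl)cyclobutane-1,3-dicarboxylic acid, via 2,4-bis(3,4-dimethoxyphenyl)cyclobutane-1,3-dicarbaldehyde 13 (not isolated)
Conditions: TEMPO (0.3 equiv), PhI(OAc)2 (5 equiv), MeCN–H2O (1:1), rt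
Reagents that add atoms: water, O
Why: PhI(OAc)2 turns TEMPO over to the oxoammonium ion, which oxidises each primary alcohol to the aldehyde and, in water, the aldehyde hydrate to the acid (nitroxyl-catalysed oxidation of a primary alcohol to a carboxylic acid). The medium is weakly acidic, so Cb and Cd should not epimerise at the stage of 13, and the trans-1,3 placement of the two side chains excludes lactol or lactone formation between them.

Step 9
Reactants: 14 diacid; 15 5,6-dihydropyridin-2(1H)-one
Product: 17 CNP0199212.1 1,1'-{[(1α,2α,3β,4β)-2,4-bis(3,4-dimethoxyphenyl)cyclobutane-1,3-diyl]dicarbonyl}bis(5,6-dihydropyridin-2(1H)-one), via bis(pivalic) mixed anhydride 16 (not isolated)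
Conditions: t-BuCOCl (2.2 equiv), Et3N (2.4 equiv), THF, −20 to 0 °C; then added to 15 (2.2 equiv) pre-treated with LiN(SiMe3)2 (2.2 equiv), THF, −78 °C; aq. NH4Cl
Reagents that add atoms: 5,6-dihydropyridin-2(1H)-one (15), O=C1C=CCCN1
Why: Pivaloyl chloride converts each carboxylate into a mixed anhydride whose tert-butyl carbonyl is the more hindered one, and the lithium amide of 15 attacks the cyclobutane carbonyl to form the imide (N-acylation of a lactam through a mixed pivalic anhydride, as used for oxazolidinones). The low temperature and the absence of excess base protect Cb and Cd against enolisation and the enelactam against conjugate addition.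

## Compound list

1 | (1α,2α,3β,4β)-cyclobutane-1,2,3,4-tetracarboxylic 1,2:3,4-dianhydride (cis,trans,cis) | O=C1[C@H]2[C@H](C(=O)O3)[C@H](C3=O)[C@H]2C(=O)O1 | starting material
2 | (1α,2α,3β,4β)-2,4-bis(hydroxymethyl)cyclobutane-1,3-dicarboxylic acid (each CO2H cis to one CH2OH; present as carboxylate before acidification) | OC(=O)[C@H]1[C@H](CO)[C@H](C(=O)O)[C@H]1CO | intermediate
3 | head-to-tail bis-lactone, cis-anti-cis 4,9-dioxatricyclo[5.3.0.0(2,6)]decane-3,8-dione | O=C1[C@H]2[C@H](CO3)[C@H](C3=O)[C@H]2CO1 | intermediate
4 | bis-lactol, 4,9-dioxatricyclo[5.3.0.0(2,6)]decane-3,8-diol (anomers) | OC1[C@H]2[C@H](CO3)[C@H](C3O)[C@H]2CO1 | intermediate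
5 | dimethyl (1-diazo-2-oxopropyl)phosphonate | COP(=O)(OC)C(=[N+]=[N-])C(C)=O | starting material
6 | (1α,2α,3β,4β)-2,4-bis(hydroxymethyl)cyclobutane-1,3-dicarbaldehyde (open-chain tautomer of 4) | O=C[C@H]1[C@H](CO)[C@H](C=O)[C@H]1CO | intermediate
7 | [(1α,2α,3β,4β)-2,4-diethynylcyclobutane-1,3-diyl]dimethanol (ethynyl groups mutually trans, each cis to one CH2OH) | C#C[C@H]1[C@H](CO)[C@H](C#C)[C@H]1CO | intermediate
8 | bis(tert-butyldimethylsilyl) ether of 7 | C#C[C@H]1[C@H](CO[Si](C)(C)C(C)(C)C)[C@H](C#C)[C@H]1CO[Si](C)(C)C(C)(C)C | intermediate
9 | 2,3-dimethoxybuta-1,3-diene | C=C(OC)C(OC)=C | starting material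
10 | bis(tert-butyldimethylsilyl) ether of [(1α,2α,3β,4β)-2,4-bis(4,5-dimethoxycyclohexa-1,4-dien-1-yl)cyclobutane-1,3-diyl]dimethanol | COC1=C(OC)CC(=CC1)[C@H]2[C@H](CO[Si](C)(C)C(C)(C)C)[C@H](C3=CCC(OC)=C(OC)C3)[C@H]2CO[Si](C)(C)C(C)(C)C | intermediate
11 | bis(tert-butyldimethylsilyl) ether of [(1α,2α,3β,4β)-2,4-bis(3,4-dimethoxyphenyl)cyclobutane-1,3-diyl]dimethanol | COc1ccc([C@H]2[C@H](CO[Si](C)(C)C(C)(C)C)[C@H](c3ccc(OC)c(OC)c3)[C@H]2CO[Si](C)(C)C(C)(C)C)cc1OC | intermediate
12 | [(1α,2α,3β,4β)-2,4-bis(3,4-dimethoxyphenyl)cyclobutane-1,3-diyl]dimethanol | COc1ccc([C@H]2[C@H](CO)[C@H](c3ccc(OC)c(OC)c3)[C@H]2CO)cc1OC | intermediate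
13 | (1α,2α,3β,4β)-2,4-bis(3,4-dimethoxyphenyl)cyclobutane-1,3-dicarbaldehyde | COc1ccc([C@H]2[C@H](C=O)[C@H](c3ccc(OC)c(OC)c3)[C@H]2C=O)cc1OC | intermediate
14 | (1α,2α,3β,4β)-2,4-bis(3,4-dimethoxyphenyl)cyclobutane-1,3-dicarboxylic acid | COc1ccc([C@H]2[C@H](C(=O)O)[C@H](c3ccc(OC)c(OC)c3)[C@H]2C(=O)O)cc1OC | intermediate
15 | 5,6-dihydropyridin-2(1H)-one | O=C1C=CCCN1 | starting material
16 | bis(pivalic) mixed anhydride of 14 | COc1ccc([C@H]2[C@H](C(=O)OC(=O)C(C)(C)C)[C@H](c3ccc(OC)c(OC)c3)[C@H]2C(=O)OC(=O)C(C)(C)C)cc1OC | intermediate
17 | CNP0199212.1, 1,1'-{[(1α,2α,3β,4β)-2,4-bis(3,4-dimethoxyphenyl)cyclobutane-1,3-diyl]dicarbonyl}bis(5,6-dihydropyridin-2(1H)-one) | COc1ccc([C@H]2[C@H](C(=O)N3CCC=CC3=O)[C@H](c3ccc(OC)c(OC)c3)[C@H]2C(=O)N2CCC=CC2=O)cc1OC | target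

## Step count and least certain steps

Total step count: 9. Longest linear sequence: 9 steps (1 to 17); compounds 5, 9 and 15 are purchased.

**Step 5 (key step).**
- Most likely to go wrong: cationic oligomerisation of the electron-rich dialkoxy diene under ZnI2, competing cyclotrimerisation or oligomerisation of the alkyne at cobalt, and stalling after the first cycloaddition. All follow from pairing a Lewis acidic catalyst system with a bis-enol ether, and from asking for two catalytic events on one molecule.
- Fallback: activate the alkynes so that the same [4+2] runs thermally with normal electron demand, and remove the activating group afterwards. It sets out from 8. Double deprotonation with n-BuLi and formylation with DMF should give the bis(propynal) F1. Heating F1 with 9 in toluene should give the bis(2-formyl-4,5-dimethoxycyclohexa-1,4-dienyl) adduct F2. DDQ should aromatise it to the bis(2-formyl-4,5-dimethoxyphenyl) compound F3. Tsuji–Wilkinson decarbonylation with RhCl(PPh3)3 in refluxing toluene removes both formyl groups and comes back to the route at 11.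

**Step 1.**
- Most likely to go wrong: absence of regiocontrol combined with incomplete separation of the two bis-lactones, because both carbonyls of each anhydride are equally exposed to hydride.
- Fallback: do the regiochemical sorting on crystalline half-esters. It sets out from 1. Methanolysis (MeOH, pyridine) gives the diacid diesters, from which the head-to-tail 2,4-bis(methoxycarbonyl)cyclobutane-1,3-dicarboxylic acid F4 is taken by fractional crystallisation. BH3·SMe2 reduces only the carboxylic acids, giving dimethyl 2,4-bis(hydroxymethyl)cyclobutane-1,3-dicarboxylate F5. Acid-catalysed lactonisation (TsOH, toluene) comes back to the route at 3.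

**Step 3.**
- Most likely to go wrong: epimerisation at Ca and Cc through enolisation of the free aldehyde in basic methanol, and slow conversion because the cis-fused lactol opens reluctantly.
- Fallback: avoid base while an aldehyde is present. It sets out from 3.
  - Opening with MeNH(OMe)·HCl and Me3Al gives the bis(hydroxy Weinreb amide) F6.
  - Silylation (t-BuMe2SiCl, imidazole) gives the bis-silyl ether F7.
  - i-Bu2AlH at −78 °C gives the bis-silylated dialdehyde F8.
  - CBr4 and PPh3 give the bis(2,2-dibromovinyl) compound F9 (Corey–Fuchs olefination).
  - n-BuLi at −78 °C converts F9 into the diyne and comes back to the route at 8, which also saves step 4.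

**Step 9.**
- Most likely to go wrong: conjugate addition of the lactam anion to the enelactam of 15 or of the product, attack at the pivaloyl carbonyl of the hindered mixed anhydride, and enolisation at Cb or Cd by excess amide base.
- Fallback: introduce the ring double bonds after the acylation. It sets out from 16 (made from 14 as in step 9). Reaction with the lithium salt of 3-(phenylselanyl)piperidin-2-one F10 (from α-selenenylation of piperidin-2-one) should give the bis(3-phenylselanyl) imide F11. Oxidation with H2O2 and pyridine in CH2Cl2 at 0 °C, followed by syn-elimination of the selenoxides, installs both C3=C4 double bonds and comes back to the route at 17.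

## Further compounds

F1 | step 5 | 3,3'-[(1α,2α,3β,4β)-2,4-bis({[tert-butyl(dimethyl)silyl]oxy}methyl)cyclobutane-1,3-diyl]bis(prop-2-ynal) | O=CC#C[C@H]1[C@H](CO[Si](C)(C)C(C)(C)C)[C@H](C#CC=O)[C@H]1CO[Si](C)(C)C(C)(C)C
F2 | step 5 | bis(tert-butyldimethylsilyl) ether of [2,4-bis(2-formyl-4,5-dimethoxycyclohexa-1,4-dien-1-yl)cyclobutane-1,3-diyl]dimethanol | COC1=C(OC)CC(=C(C=O)C1)[C@H]2[C@H](CO[Si](C)(C)C(C)(C)C)[C@H](C3=C(C=O)CC(OC)=C(OC)C3)[C@H]2CO[Si](C)(C)C(C)(C)C
F3 | step 5 | bis(tert-butyldimethylsilyl) ether of [2,4-bis(2-formyl-4,5-dimethoxyphenyl)cyclobutane-1,3-diyl]dimethanol | COc1cc(C=O)c(cc1OC)[C@H]2[C@H](CO[Si](C)(C)C(C)(C)C)[C@H](c3cc(OC)c(OC)cc3C=O)[C@H]2CO[Si](C)(C)C(C)(C)C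
F4 | step 1 | (1α,2α,3β,4β)-2,4-bis(methoxycarbonyl)cyclobutane-1,3-dicarboxylic acid | COC(=O)[C@H]1[C@H](C(=O)O)[C@H](C(=O)OC)[C@H]1C(=O)O
F5 | step 1 | dimethyl (1α,2α,3β,4β)-2,4-bis(hydroxymethyl)cyclobutane-1,3-dicarboxylate | COC(=O)[C@H]1[C@H](CO)[C@H](C(=O)OC)[C@H]1CO
F6 | step 3 | (1α,2α,3β,4β)-2,4-bis(hydroxymethyl)-N1,N3-dimethoxy-N1,N3-dimethylcyclobutane-1,3-dicarboxamide | CON(C)C(=O)[C@H]1[C@H](CO)[C@H](C(=O)N(C)OC)[C@H]1CO
F7 | step 3 | bis(tert-butyldimethylsilyl) ether of F6 | CON(C)C(=O)[C@H]1[C@H](CO[Si](C)(C)C(C)(C)C)[C@H](C(=O)N(C)OC)[C@H]1CO[Si](C)(C)C(C)(C)C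
F8 | step 3 | (1α,2α,3β,4β)-2,4-bis({[tert-butyl(dimethyl)silyl]oxy}methyl)cyclobutane-1,3-dicarbaldehyde | O=C[C@H]1[C@H](CO[Si](C)(C)C(C)(C)C)[C@H](C=O)[C@H]1CO[Si](C)(C)C(C)(C)C
F9 | step 3 | bis(tert-butyldimethylsilyl) ether of [2,4-bis(2,2-dibromovinyl)cyclobutane-1,3-diyl]dimethanol | BrC(Br)=C[C@H]1[C@H](CO[Si](C)(C)C(C)(C)C)[C@H](C=C(Br)Br)[C@H]1CO[Si](C)(C)C(C)(C)C
F10 | step 9 | 3-(phenylselanyl)piperidin-2-one | O=C1NCCCC1[Se]c1ccccc1
F11 | step 9 | 1,1'-{[(1α,2α,3β,4β)-2,4-bis(3,4-dimethoxyphenyl)cyclobutane-1,3-diyl]dicarbonyl}bis[3-(phenylselanyl)piperidin-2-one] | COc1ccc([C@H]2[C@H](C(=O)N3CCCC([Se]c4ccccc4)C3=O)[C@H](c3ccc(OC)c(OC)c3)[C@H]2C(=O)N2CCCC([Se]c3ccccc3)C2=O)cc1OC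
A1 | alternative 1 | 2,4-bis(6-oxo-3,6-dihydropyridine-1(2H)-carbonyl)cyclobutane-1,3-dicarboxylic acid | OC(=O)[C@H]2[C@H](C(=O)N3CCC=CC3=O)[C@H](C(=O)O)[C@H]2C(=O)N2CCC=CC2=O
A2 | alternative 2 | methyl N-[(E)-(3,4-dimethoxyphenyl)methylidene]glycinate | COC(=O)C/N=C/c1ccc(OC)c(OC)c1
A3 | alternative 2 | methyl (Z)-3-(3,4-dimethoxyphenyl)acrylate | COC(=O)/C=C\c1ccc(OC)c(OC)c1
A4 | alternative 2 | dimethyl 3,5-bis(3,4-dimethoxyphenyl)pyrrolidine-2,4-dicarboxylate (2,5-cis, 3,4-cis, 2,3-trans) | N1[C@H](C(=O)OC)[C@@H](c2ccc(OC)c(OC)c2)[C@@H](C(=O)OC)[C@@H]1c1ccc(OC)c(OC)c1
A5 | alternative 3 | trans-N1,N3-di(quinolin-8-yl)cyclobutane-1,3-dicarboxamide | O=C(Nc1cccc2cccnc12)[C@H]1C[C@@H](C1)C(=O)Nc1cccc2cccnc12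
A6 | alternative 3 | 4-iodo-1,2-dimethoxybenzene | COc1ccc(I)cc1OC
A7 | alternative 3 | 2,4-bis(3,4-dimethoxyphenyl)-N1,N3-di(quinolin-8-yl)cyclobutane-1,3-dicarboxamide | COc1ccc([C@H]2[C@H](C(=O)Nc3cccc4cccnc34)[C@H](c3ccc(OC)c(OC)c3)[C@H]2C(=O)Nc2cccc3cccnc23)cc1OC
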